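**Retrosynthetic overview**
1. Target 30 ← desilylation ← Yamaguchi closure of the 7-membered lactone (ring C, O4–C16) on seco-acid 27 ← allylic oxidation of an isopropenyl group.
2. Tetrahydrofuran (ring B) ← one acid-triggered cascade on epoxy-ketal 23: ketal unmasking (C5 ketone) and 5-exo opening of the (12S,13S)-epoxide by O9.
3. 23 ← Achmatowicz rearrangement of the macrocyclic furfuryl alcohol 18 (key step: the furan is the latent C5–C8 keto unit; MeLi then sets C8 from C9).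
4. 14-membered carbocycle (ring A) ← intramolecular enolate C-alkylation (C10–C11) of acetylfuran allylic bromide 15; C9 by Noyori transfer hydrogenation.
5. 15 ← (R)-limonene (C1–C4, C13–C17) + Wittig unit (C11, C12) + furan (C5–C8, joined at C4 by lithiation–borylation) + acetyl (C9, C10). Ring order: furan → ring A → pyranone → ring B → ring C.

Assumption: locants run C1 (CH bearing C15(=C17H2)–C16) → C4 (O-bearing quaternary C) → C5 (C=O) → C8 (C(Me)OH) → C9/C12 (THF carbons) → C13 (CHOH) → C14; the given SMILES is then (1R,4R,8R,9R,12R,13S). The ketal carbon C5 in 19–23 is an inconsequential anomer mixture and is drawn without configuration.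

**Step 1**
Reactants: 1 furan
Product: 4 2-(furan-2-yl)-5,5-dimethyl-1,3,2-dioxaborinane, via furan-2-yllithium 2 (not isolated), via lithium furan-2-yl(triisopropoxy)borate 3 (not isolated)
Conditions: n-BuLi, THF, −78 to 0 °C; B(OiPr)3, −78 °C; then neopentyl glycol, AcOH, 25 °C
Reagents that add atoms: triisopropyl borate CC(C)OB(OC(C)C)OC(C)C; 2,2-dimethylpropane-1,3-diol OCC(C)(C)CO
Why: α-Lithiation of furan, borylation to the ate complex and transesterification with the diol give the boronic ester; no stereocenter is formed.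

**Step 2**
Reactants: 5 (R)-(+)-limonene
Product: 7 (3R)-6-oxo-3-(prop-1-en-2-yl)heptanal, via ring ozonide 6 (not isolated)
Conditions: O3 (1 equiv, dye end point), CH2Cl2, −78 °C; Me2S
Reagents that add atoms: ozone [O-][O+]=O
Why: Ozonolysis cleaves the electron-rich trisubstituted ring alkene faster than the 1,1-disubstituted isopropenyl group; C1 comes unchanged from the chiral pool.

**Step 3**
Reactants: 7 (3R)-6-oxo-3-(prop-1-en-2-yl)heptanal
Product: 8 ethyl (2E,5R)-2-methyl-8-oxo-5-(prop-1-en-2-yl)non-2-enoate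
Conditions: Ph3P=C(CH3)CO2Et, CH2Cl2, 25 °C
Reagents that add atoms: ethyl 2-(triphenyl-λ5-phosphanylidene)propanoate CCOC(=O)C(C)=P(c1ccccc1)(c1ccccc1)c1ccccc1
Why: Wittig olefination with a stabilized ylide is aldehyde-selective over the methyl ketone and E-selective, fixing the (12E) geometry.

**Step 4**
Reactants: 8 ethyl (2E,5R)-2-methyl-8-oxo-5-(prop-1-en-2-yl)non-2-enoate
Product: 9 ethyl (2E,5R,8R)-8-hydroxy-2-methyl-5-(prop-1-en-2-yl)non-2-enoate
Conditions: (R)-selective alcohol dehydrogenase from Lactobacillus kefir, NADP+ (cat.), i-PrOH, MgCl2, phosphate buffer pH 7, 30 °C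
Reagents that add atoms: none
Why: Enzymatic (anti-Prelog) ketone reduction distinguishes methyl from the CH2 chain and gives the (R)-carbinol, whose C–O stereochemistry becomes that of C4.

**Step 5**
Reactants: 9 ethyl (2E,5R,8R)-8-hydroxy-2-methyl-5-(prop-1-en-2-yl)non-2-enoate
Product: 10 ethyl (2E,5R,8R)-2-methyl-5-(prop-1-en-2-yl)-8-{[2,4,6-tri(propan-2-yl)benzoyl]oxy}non-2-enoate
Conditions: 2,4,6-(i-Pr)3C6H2COCl, Et3N, DMAP (cat.), CH2Cl2, 40 °C
Reagents that add atoms: 2,4,6-tri(propan-2-yl)benzoyl chloride CC(C)c1cc(C(C)C)c(C(Cl)=O)c(C(C)C)c1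
Why: DMAP-catalysed acylation installs the hindered benzoate that directs and stabilises α-lithiation; the carbinol configuration is untouched.

**Step 6**
Reactants: 10 ethyl (2E,5R,8R)-2-methyl-5-(prop-1-en-2-yl)-8-{[2,4,6-tri(propan-2-yl)benzoyl]oxy}non-2-enoate
Product: 11 (2R,5R,7E)-9-hydroxy-8-methyl-5-(prop-1-en-2-yl)non-7-en-2-yl 2,4,6-tri(propan-2-yl)benzoate
Conditions: i-Bu2AlH (2.3 equiv), CH2Cl2, −78 °C
Reagents that add atoms: none
Why: Hydride reduction of the enoate to the allylic alcohol; the sterically shielded triisopropylbenzoate is not attacked.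

**Step 7**
Reactants: 11 (2R,5R,7E)-9-hydroxy-8-methyl-5-(prop-1-en-2-yl)non-7-en-2-yl 2,4,6-tri(propan-2-yl)benzoate; 4 2-(furan-2-yl)-5,5-dimethyl-1,3,2-dioxaborinane
Product: 13 (2E,5R,8R)-8-(furan-2-yl)-2-methyl-5-(prop-1-en-2-yl)non-2-ene-1,8-diol, via tertiary boronic ester 12 (not isolated)
Conditions: s-BuLi (2.5 equiv), TMEDA, CPME, −60 °C; 4; MgBr2·OEt2, MeOH, −60 to 40 °C; then NaOH, H2O2, THF, 0 °C
Reagents that add atoms: hydrogen peroxide OO
Why: Lithiation–borylation (1,2-metalate rearrangement): retentive α-lithiation and borylation, anti-periplanar furyl migration with loss of the benzoate, and retentive C–B oxidation replace H by furyl while keeping the C–O stereochemistry, giving (R)-C4.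

**Step 8**
Reactants: 13 (2E,5R,8R)-8-(furan-2-yl)-2-methyl-5-(prop-1-en-2-yl)non-2-ene-1,8-diol
Product: 14 1-{5-[(2R,5R,7E)-2,9-dihydroxy-8-methyl-5-(prop-1-en-2-yl)non-7-en-2-yl]furan-2-yl}ethan-1-one
Conditions: n-BuLi (3.3 equiv), THF, −78 to 0 °C; MeC(O)N(OMe)Me, −78 to 25 °C
Reagents that add atoms: N-methoxy-N-methylacetamide CC(=O)N(C)OC
Why: After both hydroxyls are deprotonated the free furan α-position is lithiated and acylated by the Weinreb amide, whose tetrahedral intermediate stops at the ketone (C9, C10).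

**Step 9**
Reactants: 14 1-{5-[(2R,5R,7E)-2,9-dihydroxy-8-methyl-5-(prop-1-en-2-yl)non-7-en-2-yl]furan-2-yl}ethan-1-one
Product: 15 1-{5-[(2R,5R,7E)-9-bromo-2-hydroxy-8-methyl-5-(prop-1-en-2-yl)non-7-en-2-yl]furan-2-yl}ethan-1-one
Conditions: CBr4, PPh3, CH2Cl2, 0 °C
Reagents that add atoms: carbon tetrabromide BrC(Br)(Br)Br
Why: The Appel reaction converts only the primary allylic alcohol; the tertiary alcohol cannot undergo SN2 and the acyl group suppresses furfuryl ionisation.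

**Step 10**
Reactants: 15 1-{5-[(2R,5R,7E)-9-bromo-2-hydroxy-8-methyl-5-(prop-1-en-2-yl)non-7-en-2-yl]furan-2-yl}ethan-1-one
Product: 16 (1R,4R,12E)-5,8-epoxy-4-hydroxy-4,12-dimethyl-1-(prop-1-en-2-yl)cyclotetradeca-5,7,12-trien-9-one (2,5-furanophane)
Conditions: LiN(SiMe3)2 (2.2 equiv), THF, −78 to 0 °C, slow addition (0.001 M)
Reagents that add atoms: none
Why: Intramolecular enolate C-alkylation (SN2 at the primary allylic bromide, only the acetyl CH3 is enolisable) closes ring A under high dilution, as in furanocembranoid macrocyclisations.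

**Step 11**
Reactants: 16 (1R,4R,12E)-5,8-epoxy-4-hydroxy-4,12-dimethyl-1-(prop-1-en-2-yl)cyclotetradeca-5,7,12-trien-9-one
Product: 17 (1R,4R,12E)-5,8-epoxy-4,12-dimethyl-1-(prop-1-en-2-yl)-4-[(triethylsilyl)oxy]cyclotetradeca-5,7,12-trien-9-one
Conditions: Et3SiOTf, 2,6-lutidine, CH2Cl2, −78 °C
Reagents that add atoms: triethylsilyl trifluoromethanesulfonate CC[Si](CC)(CC)OS(=O)(=O)C(F)(F)F
Why: Silyl triflate silylation blocks the tertiary C4 hydroxyl so that only O9 can take part in the later furan rearrangement.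

**Step 12**
Reactants: 17 (1R,4R,12E)-5,8-epoxy-4,12-dimethyl-1-(prop-1-en-2-yl)-4-[(triethylsilyl)oxy]cyclotetradeca-5,7,12-trien-9-one
Product: 18 (1R,4R,9R,12E)-5,8-epoxy-4,12-dimethyl-1-(prop-1-en-2-yl)-4-[(triethylsilyl)oxy]cyclotetradeca-5,7,12-trien-9-ol
Conditions: RuCl[(R,R)-TsDPEN](p-cymene) (1 mol %), HCO2Na, H2O/DMF, 40 °C
Reagents that add atoms: none
Why: Noyori asymmetric transfer hydrogenation of the heteroaryl ketone under neutral formate conditions; the (R,R)-catalyst delivers hydride to give (9R).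

**Step 13**
Reactants: 18 (1R,4R,9R,12E)-5,8-epoxy-4,12-dimethyl-1-(prop-1-en-2-yl)-4-[(triethylsilyl)oxy]cyclotetradeca-5,7,12-trien-9-ol
Product: 20 (1R,4R,9R,12E)-5,9-epoxy-5-methoxy-4,12-dimethyl-1-(prop-1-en-2-yl)-4-[(triethylsilyl)oxy]cyclotetradeca-6,12-dien-8-one, via hemiketal pyranone 19 (not isolated)
Conditions: VO(acac)2 (5 mol %), t-BuOOH (1.1 equiv), CH2Cl2, 0 °C; then MeOH, PPTS, 25 °C
Reagents that add atoms: tert-butyl hydroperoxide CC(C)(C)OO; methanol CO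
Why: Achmatowicz rearrangement: hydroxyl-directed VO(acac)2-catalysed oxidation of the furan, opening to the cis-enedione and hemiketalisation by O9 give the pyranone (C5 ketal, C8 ketone), which is locked as the methyl glycoside; C9 is unchanged.

**Step 14**
Reactants: 20 (1R,4R,9R,12E)-5,9-epoxy-5-methoxy-4,12-dimethyl-1-(prop-1-en-2-yl)-4-[(triethylsilyl)oxy]cyclotetradeca-6,12-dien-8-one
Product: 21 (1R,4R,9R,12E)-5,9-epoxy-5-methoxy-4,12-dimethyl-1-(prop-1-en-2-yl)-4-[(triethylsilyl)oxy]cyclotetradec-12-en-8-one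
Conditions: [(Ph3P)CuH]6 (5 mol %), H2 (35 bar), t-BuOH, toluene, 25 °C
Reagents that add atoms: none
Why: [(Ph3P)CuH]6-catalysed conjugate reduction saturates only the enone C6=C7; the isolated trisubstituted and isopropenyl alkenes are not touched.

**Step 15**
Reactants: 21 (1R,4R,9R,12E)-5,9-epoxy-5-methoxy-4,12-dimethyl-1-(prop-1-en-2-yl)-4-[(triethylsilyl)oxy]cyclotetradec-12-en-8-one
Product: 22 (1R,4R,8R,9R,12E)-5,9-epoxy-5-methoxy-4,8,12-trimethyl-1-(prop-1-en-2-yl)-4-[(triethylsilyl)oxy]cyclotetradec-12-en-8-ol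
Conditions: MeLi, Et2O, −78 °C
Reagents that add atoms: methyllithium [Li]C
Why: 1,2-Addition of MeLi to the tetrahydropyranone by equatorial attack, anti to the adjacent equatorial C10 substituent, places OH cis to C10 and gives (8R).

**Step 16**
Reactants: 22 (1R,4R,8R,9R,12E)-5,9-epoxy-5-methoxy-4,8,12-trimethyl-1-(prop-1-en-2-yl)-4-[(triethylsilyl)oxy]cyclotetradec-12-en-8-ol
Product: 23 (1R,4R,8R,9R,12S,13S)-5,9:12,13-diepoxy-5-methoxy-4,8,12-trimethyl-1-(prop-1-en-2-yl)-4-[(triethylsilyl)oxy]cyclotetradecan-8-ol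
Conditions: ent-Shi ketone (L-fructose-derived, 0.3 equiv), 2KHSO5·KHSO4·K2SO4, K2CO3, Na2B4O7 buffer, MeCN/CH2(OMe)2, 0 °C
Reagents that add atoms: potassium peroxymonosulfate [K+].[O-]S(=O)(=O)OO
Why: Shi asymmetric epoxidation is reagent-controlled and prefers the trisubstituted (E)-alkene over the 1,1-disubstituted isopropenyl group, giving the (12S,13S)-epoxide.

**Step 17**
Reactants: 23 (1R,4R,8R,9R,12S,13S)-5,9:12,13-diepoxy-5-methoxy-4,8,12-trimethyl-1-(prop-1-en-2-yl)-4-[(triethylsilyl)oxy]cyclotetradecan-8-ol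
Product: 24 (1R,4R,8R,9R,12R,13S)-9,12-epoxy-4,8,13-trihydroxy-4,8,12-trimethyl-1-(prop-1-en-2-yl)cyclotetradecan-5-one
Conditions: p-TsOH·H2O (0.2 equiv), acetone/H2O 10:1, 0 to 25 °C
Reagents that add atoms: water O
Why: Acid cascade: ketal hydrolysis frees the C5 ketone and O9, which opens the epoxide 5-exo at tertiary C12 with inversion (12R, C13 retained) to the trans-tetrahydrofuran, and the tertiary silyl ether is solvolysed.

**Step 18**
Reactants: 24 (1R,4R,8R,9R,12R,13S)-9,12-epoxy-4,8,13-trihydroxy-4,8,12-trimethyl-1-(prop-1-en-2-yl)cyclotetradecan-5-one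
Product: 25 (1R,4R,8R,9R,12R,13S)-9,12-epoxy-4,8-dihydroxy-4,8,12-trimethyl-1-(prop-1-en-2-yl)-13-[(triethylsilyl)oxy]cyclotetradecan-5-one
Conditions: Et3SiCl, imidazole, DMF, 0 °C
Reagents that add atoms: chlorotriethylsilane CC[Si](Cl)(CC)CC
Why: Selective silylation of the only secondary alcohol masks O13, which would otherwise close a 6-membered lactone in step 20.

**Step 19**
Reactants: 25 (1R,4R,8R,9R,12R,13S)-9,12-epoxy-4,8-dihydroxy-4,8,12-trimethyl-1-(prop-1-en-2-yl)-13-[(triethylsilyl)oxy]cyclotetradecan-5-one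
Product: 27 2-[(1R,4R,8R,9R,12R,13S)-9,12-epoxy-4,8-dihydroxy-4,8,12-trimethyl-5-oxo-13-[(triethylsilyl)oxy]cyclotetradecyl]prop-2-enoic acid, via enal 26 (not isolated)
Conditions: SeO2, 1,4-dioxane, 60 °C; then NaClO2, NaH2PO4, 2-methylbut-2-ene, t-BuOH/H2O, 0 °C
Reagents that add atoms: selenium dioxide O=[Se]=O; sodium chlorite [Na+].[O-]Cl=O
Why: Riley allylic oxidation of the isopropenyl methyl (the only alkene left) to the 2-substituted acrolein, then Pinnick oxidation to the acrylic acid; no stereocenter changes.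

**Step 20**
Reactants: 27 2-[(1R,4R,8R,9R,12R,13S)-9,12-epoxy-4,8-dihydroxy-4,8,12-trimethyl-5-oxo-13-[(triethylsilyl)oxy]cyclotetradecyl]prop-2-enoic acid
Product: 29 13-O-triethylsilyl ether of the target, via mixed anhydride 28 (not isolated)
Conditions: 2,4,6-Cl3C6H2COCl, Et3N, THF, 25 °C; then DMAP, toluene, 80 °C (0.001 M)
Reagents that add atoms: none
Why: Yamaguchi lactonisation acylates the tertiary α-ketol hydroxyl O4 (tertiary α-ketols, as in 17-hydroxy-20-keto steroids, are acylated by mixed anhydrides) to close ring C; O8 would need an 11-membered ring.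

**Step 21**
Reactants: 29 13-O-triethylsilyl ether of the target
Product: 30 CNP0266269.1
Conditions: HF·pyridine, pyridine/THF, 0 to 25 °C
Reagents that add atoms: none
Why: Fluoride-mediated desilylation releases O13 without touching the α-methylene lactone or the stereocenters.

**Compound list**
1 | furan | c1ccoc1 | starting material
2 | furan-2-yllithium | [Li]c1ccco1 | intermediate
3 | lithium (furan-2-yl)tri(propan-2-yloxy)borate | [Li+].CC(C)O[B-](OC(C)C)(OC(C)C)c1ccco1 | intermediate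
4 | 2-(furan-2-yl)-5,5-dimethyl-1,3,2-dioxaborinane | CC1(C)COB(OC1)c1ccco1 | intermediate
5 | (R)-(+)-limonene | CC1=CC[C@@H](CC1)C(C)=C | starting material
6 | 1,2,4-trioxolane (ozonide) across the ring alkene of 5 | CC12CC[C@H](CC(O1)OO2)C(C)=C | intermediate
7 | (3R)-6-oxo-3-(prop-1-en-2-yl)heptanal | O=CC[C@@H](CCC(C)=O)C(C)=C | intermediate
8 | ethyl (2E,5R)-2-methyl-8-oxo-5-(prop-1-en-2-yl)non-2-enoate | CCOC(=O)C(/C)=C/C[C@@H](CCC(C)=O)C(C)=C | intermediate
9 | ethyl (2E,5R,8R)-8-hydroxy-2-methyl-5-(prop-1-en-2-yl)non-2-enoate | CCOC(=O)C(/C)=C/C[C@@H](CC[C@@H](C)O)C(C)=C | intermediate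
10 | ethyl (2E,5R,8R)-2-methyl-5-(prop-1-en-2-yl)-8-{[2,4,6-tri(propan-2-yl)benzoyl]oxy}non-2-enoate | CCOC(=O)C(/C)=C/C[C@@H](CC[C@@H](C)OC(=O)c1c(C(C)C)cc(C(C)C)cc1C(C)C)C(C)=C | intermediate
11 | (2R,5R,7E)-9-hydroxy-8-methyl-5-(prop-1-en-2-yl)non-7-en-2-yl 2,4,6-tri(propan-2-yl)benzoate | OC/C(C)=C/C[C@@H](CC[C@@H](C)OC(=O)c1c(C(C)C)cc(C(C)C)cc1C(C)C)C(C)=C | intermediate
12 | (2E,5R,8S)-8-(5,5-dimethyl-1,3,2-dioxaborinan-2-yl)-8-(furan-2-yl)-2-methyl-5-(prop-1-en-2-yl)non-2-en-1-ol | OC/C(C)=C/C[C@@H](CC[C@@](c1ccco1)(C)B1OCC(C)(C)CO1)C(C)=C | intermediate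
13 | (2E,5R,8R)-8-(furan-2-yl)-2-methyl-5-(prop-1-en-2-yl)non-2-ene-1,8-diol | OC/C(C)=C/C[C@@H](CC[C@@](c1ccco1)(C)O)C(C)=C | intermediate
14 | 1-{5-[(2R,5R,7E)-2,9-dihydroxy-8-methyl-5-(prop-1-en-2-yl)non-7-en-2-yl]furan-2-yl}ethan-1-one | OC/C(C)=C/C[C@@H](CC[C@@](c1ccc(C(C)=O)o1)(C)O)C(C)=C | intermediate
15 | 1-{5-[(2R,5R,7E)-9-bromo-2-hydroxy-8-methyl-5-(prop-1-en-2-yl)non-7-en-2-yl]furan-2-yl}ethan-1-one | BrC/C(C)=C/C[C@@H](CC[C@@](c1ccc(C(C)=O)o1)(C)O)C(C)=C | intermediate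
16 | (1R,4R,12E)-5,8-epoxy-4-hydroxy-4,12-dimethyl-1-(prop-1-en-2-yl)cyclotetradeca-5,7,12-trien-9-one | O=C1CC/C(C)=C/C[C@@H](CC[C@@](C)(O)c2ccc1o2)C(C)=C | intermediate
17 | 4-O-triethylsilyl ether of 16 | O=C1CC/C(C)=C/C[C@@H](CC[C@@](C)(O[Si](CC)(CC)CC)c2ccc1o2)C(C)=C | intermediate
18 | (1R,4R,9R,12E)-5,8-epoxy-4,12-dimethyl-1-(prop-1-en-2-yl)-4-[(triethylsilyl)oxy]cyclotetradeca-5,7,12-trien-9-ol | O[C@@H]1CC/C(C)=C/C[C@@H](CC[C@@](C)(O[Si](CC)(CC)CC)c2ccc1o2)C(C)=C | intermediate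
19 | (1R,4R,9R,12E)-5,9-epoxy-5-hydroxy-4,12-dimethyl-1-(prop-1-en-2-yl)-4-[(triethylsilyl)oxy]cyclotetradeca-6,12-dien-8-one | OC12C=CC(=O)[C@H](O1)CC/C(C)=C/C[C@@H](CC[C@@]2(C)O[Si](CC)(CC)CC)C(C)=C | intermediate
20 | 5-O-methyl ketal of 19 | COC12C=CC(=O)[C@H](O1)CC/C(C)=C/C[C@@H](CC[C@@]2(C)O[Si](CC)(CC)CC)C(C)=C | intermediate
21 | (1R,4R,9R,12E)-5,9-epoxy-5-methoxy-4,12-dimethyl-1-(prop-1-en-2-yl)-4-[(triethylsilyl)oxy]cyclotetradec-12-en-8-one | COC12CCC(=O)[C@H](O1)CC/C(C)=C/C[C@@H](CC[C@@]2(C)O[Si](CC)(CC)CC)C(C)=C | intermediate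
22 | (1R,4R,8R,9R,12E)-5,9-epoxy-5-methoxy-4,8,12-trimethyl-1-(prop-1-en-2-yl)-4-[(triethylsilyl)oxy]cyclotetradec-12-en-8-ol | COC12CC[C@@](C)(O)[C@H](O1)CC/C(C)=C/C[C@@H](CC[C@@]2(C)O[Si](CC)(CC)CC)C(C)=C | intermediate
23 | (1R,4R,8R,9R,12S,13S)-5,9:12,13-diepoxy-5-methoxy-4,8,12-trimethyl-1-(prop-1-en-2-yl)-4-[(triethylsilyl)oxy]cyclotetradecan-8-ol | COC12CC[C@@](C)(O)[C@H](O1)CC[C@]3(C)O[C@H]3C[C@@H](CC[C@@]2(C)O[Si](CC)(CC)CC)C(C)=C | intermediate
24 | (1R,4R,8R,9R,12R,13S)-9,12-epoxy-4,8,13-trihydroxy-4,8,12-trimethyl-1-(prop-1-en-2-yl)cyclotetradecan-5-one | CC(=C)[C@@H]1CC[C@@](C)(O)C(=O)CC[C@@](C)(O)[C@H]2CC[C@@](C)(O2)[C@@H](O)C1 | intermediate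
25 | 13-O-triethylsilyl ether of 24 | CC(=C)[C@@H]1CC[C@@](C)(O)C(=O)CC[C@@](C)(O)[C@H]2CC[C@@](C)(O2)[C@@H](O[Si](CC)(CC)CC)C1 | intermediate
26 | 2-[(1R,4R,8R,9R,12R,13S)-9,12-epoxy-4,8-dihydroxy-4,8,12-trimethyl-5-oxo-13-[(triethylsilyl)oxy]cyclotetradecyl]prop-2-enal | O=CC(=C)[C@@H]1CC[C@@](C)(O)C(=O)CC[C@@](C)(O)[C@H]2CC[C@@](C)(O2)[C@@H](O[Si](CC)(CC)CC)C1 | intermediate
27 | 2-[(1R,4R,8R,9R,12R,13S)-9,12-epoxy-4,8-dihydroxy-4,8,12-trimethyl-5-oxo-13-[(triethylsilyl)oxy]cyclotetradecyl]prop-2-enoic acid | OC(=O)C(=C)[C@@H]1CC[C@@](C)(O)C(=O)CC[C@@](C)(O)[C@H]2CC[C@@](C)(O2)[C@@H](O[Si](CC)(CC)CC)C1 | intermediate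
28 | mixed anhydride of 27 with 2,4,6-trichlorobenzoic acid | O=C(OC(=O)c1c(Cl)cc(Cl)cc1Cl)C(=C)[C@@H]1CC[C@@](C)(O)C(=O)CC[C@@](C)(O)[C@H]2CC[C@@](C)(O2)[C@@H](O[Si](CC)(CC)CC)C1 | intermediate
29 | 13-O-triethylsilyl ether of the target | C=C1C(=O)O[C@]2(C)CC[C@@H]1C[C@H](O[Si](CC)(CC)CC)[C@@]1(C)CC[C@@H](O1)[C@](C)(O)CCC2=O | intermediate
30 | CNP0266269.1 | C=C1C(=O)O[C@]2(C)CC[C@@H]1C[C@H](O)[C@@]1(C)CC[C@@H](O1)[C@](C)(O)CCC2=O | target

**Totals**
Total step count: 21. Longest linear sequence: 20 steps (5 → 30, steps 2–21); furan enters through step 1 and joins at step 7.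

**Steps most likely to fail, with fallbacks**

Step 7 (furyl migration onto a hindered dialkyl carbenoid may be slow or reversible). The fallback sets out from ketone 8 and forms the C4–furan bond by 1,2-addition instead of 1,2-metalate rearrangement. (2-Furyl)AlEt2·THF, made from 2 and Et2AlCl, is added to 8 under Ti(OiPr)4/BINOL catalysis, the BINOL enantiomer being chosen for the 8R epimer. This gives ethyl (2E,5R,8R)-8-(furan-2-yl)-8-hydroxy-2-methyl-5-(prop-1-en-2-yl)non-2-enoate F1. Reduction of F1 with i-Bu2AlH returns to the route at diol 13.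

Step 10 (macrocyclic enolate alkylation may give O-alkylation or oligomers). The fallback sets out from keto-diol 14 and closes the ring by C=C formation instead of SN2. MnO2 oxidation of the allylic alcohol gives (2E,5R,8R)-8-(5-acetylfuran-2-yl)-8-hydroxy-2-methyl-5-(prop-1-en-2-yl)non-2-enal F2. Intramolecular Claisen–Schmidt aldol condensation (Ba(OH)2, EtOH, high dilution) gives (1R,4R,10E,12E)-5,8-epoxy-4-hydroxy-4,12-dimethyl-1-(prop-1-en-2-yl)cyclotetradeca-5,7,10,12-tetraen-9-one F3. Conjugate reduction of the C10=C11 bond with [(Ph3P)CuH]6/H2 comes back to the route at macrocycle 16.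

Step 20 (acylation of the tertiary α-ketol may fail or give oligomers). The fallback sets out from enal 26, isolated after the SeO2 stage, and uses the aldehyde oxidation level instead of an activated acid. O4 adds reversibly to the aldehyde to give the 7-membered C16 lactol of the 13-O-triethylsilyl target F4. Oxidation of F4 in situ (TEMPO cat., PhI(OAc)2, CH2Cl2, or Ag2CO3 on Celite, toluene, 80 °C) comes back to the route at lactone 29.

**Further compounds**
F1 | step 7 | ethyl (2E,5R,8R)-8-(furan-2-yl)-8-hydroxy-2-methyl-5-(prop-1-en-2-yl)non-2-enoate | CCOC(=O)C(/C)=C/C[C@@H](CC[C@@](c1ccco1)(C)O)C(C)=C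
F2 | step 10 | (2E,5R,8R)-8-(5-acetylfuran-2-yl)-8-hydroxy-2-methyl-5-(prop-1-en-2-yl)non-2-enal | O=C/C(C)=C/C[C@@H](CC[C@@](c1ccc(C(C)=O)o1)(C)O)C(C)=C
F3 | step 10 | (1R,4R,10E,12E)-5,8-epoxy-4-hydroxy-4,12-dimethyl-1-(prop-1-en-2-yl)cyclotetradeca-5,7,10,12-tetraen-9-one | O=C1/C=C/C(C)=C/C[C@@H](CC[C@@](C)(O)c2ccc1o2)C(C)=C
F4 | step 20 | C16 lactol of the 13-O-triethylsilyl target | C=C1C(O)O[C@]2(C)CC[C@@H]1C[C@H](O[Si](CC)(CC)CC)[C@@]1(C)CC[C@@H](O1)[C@](C)(O)CCC2=O
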